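**Assumption:** the target, 6-hydroxy-7-methoxy-3-(2,4,5-trimethoxyphenyl)-4H-chromen-4-one, has no stereocentre and is achiral, so there is no enantiomer to select. The one stereocentre that appears on the way (C3 of 9 and 10) is formed racemic and removed in the last step.

**Retrosynthetic overview**
1. Target 11 ⇐ isoflavanone 10 by C2–C3 dehydrogenation (aromatisation of ring C, last step).
2. 10 ⇐ C3–C1' bond between a C3 enolonium species (umpoled enolate of the chromanone, made from silyl enol ether 5 and Koser's reagent) and 1,2,4-trimethoxybenzene used as a C–H nucleophile; both carbons are natively nucleophilic.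
3. 5 ⇐ chromanone 4 by double silylation (enol ether plus a transient cap on the phenol, so no separate protecting-group steps).
4. 4 ⇐ methoxyhydroquinone + 3-chloropropanoic acid (Friedel–Crafts acylation, then O-alkylative ring closure).
5. Ring order: ring A is bought, ring C is closed on it first, ring B is attached intact in the key step.

**Route**

Step 1
Reactants: 1 2-methoxybenzene-1,4-diol (methoxyhydroquinone); 2 3-chloropropanoic acid
Product: 4 6-hydroxy-7-methoxychroman-4-one, via chloroketone 3 (not isolated)
Conditions: TfOH (3 equiv), 80 °C, 1 h, N2; then poured into degassed 2 M aq. NaOH, 0 °C to rt, 2 h; HCl to pH 2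
Reagents that add atoms: none
Why: Friedel–Crafts acylation in triflic acid goes at C5 of 1 (para to OMe and ortho to the 4-OH, the only unhindered position activated by two oxygens), and the ortho-phenoxide then closes ring C by intramolecular displacement of chloride (6-exo-tet), the standard two-stage chroman-4-one synthesis; no stereocentre is formed.

Step 2
Reactants: 4 6-hydroxy-7-methoxychroman-4-one
Product: 5 7-methoxy-4,6-bis(trimethylsilyloxy)-2H-chromene
Conditions: TMSOTf (2.3 equiv), Et3N (3 equiv), CH2Cl2, 0 °C to rt, 1 h; pentane, filter, concentrate; used crude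
Reagents that add atoms: trimethylsilyl trifluoromethanesulfonate (TMSOTf), C[Si](C)(C)OS(=O)(=O)C(F)(F)F
Why: Soft enolisation gives the 4-silyloxy-2H-chromene (silyl enol ether formation) and at the same time caps the oxidation-prone phenol as its trimethylsilyl ether; no stereocentre is formed.

Step 3
Reactants: 5 7-methoxy-4,6-bis(trimethylsilyloxy)-2H-chromene; 6 hydroxy(tosyloxy)iodobenzene (Koser's reagent, PhI(OH)OTs); 7 1,2,4-trimethoxybenzene
Product: 10 (±)-6-hydroxy-7-methoxy-3-(2,4,5-trimethoxyphenyl)chroman-4-one, via enolonium tosylate 8 (not isolated), via silyl ether 9 (not isolated)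
Conditions: 6 (1.1 equiv), BF3·OEt2 (1.5 equiv), CH2Cl2, rt then −78 °C; add 5, 5 min; add 7 (3 equiv), −78 to −20 °C; then 1 M HCl, THF, rt
Reagents that add atoms: none
Why: Proposed new method: BF3-activated Koser's reagent exchanges the enol silyl group for trivalent iodine to give a discrete enolonium species at −78 °C in which the natively nucleophilic C3 is a strong electrophile, and 1,2,4-trimethoxybenzene (more nucleophilic on the Mayr scale than the allylsilanes known to capture such species, and added only after the oxidant is consumed) attacks through its C5 (para to the 2-OMe, ortho to the 4-OMe) in a Friedel–Crafts-type substitution with loss of iodobenzene, the closest known reaction type being the umpolung α-arylation of ketone enolonium species with indoles and pyrroles; the new C3 stereocentre is formed racemic and is erased in step 4, and the aryl silyl ether is cleaved in the acidic work-up.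

Step 4
Reactants: 10 (±)-6-hydroxy-7-methoxy-3-(2,4,5-trimethoxyphenyl)chroman-4-one
Product: 11 6-hydroxy-7-methoxy-3-(2,4,5-trimethoxyphenyl)-4H-chromen-4-one
Conditions: I2 (10 mol%), DMSO, 110 °C, 3 h, Ar; aq. Na2S2O3
Reagents that add atoms: none
Why: Iodine-catalysed dehydrogenation of a chroman-4-one in DMSO (α-iodination of the enol at C3, loss of HI to the conjugated 4-pyranone, DMSO reoxidising HI), the reaction type that turns phenolic flavanones into flavones; it removes the C3 stereocentre and leaves the free phenol and the methyl ethers alone.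

**Compound list**
1 | 2-methoxybenzene-1,4-diol (methoxyhydroquinone) | COc1cc(O)ccc1O | starting material
2 | 3-chloropropanoic acid | OC(=O)CCCl | starting material
3 | 3-chloro-1-(2,5-dihydroxy-4-methoxyphenyl)propan-1-one (chloroketone) | COc1cc(O)c(C(=O)CCCl)cc1O | intermediate
4 | 6-hydroxy-7-methoxychroman-4-one | COc1cc2OCCC(=O)c2cc1O | intermediate
5 | 7-methoxy-4,6-bis(trimethylsilyloxy)-2H-chromene | COc1cc2OCC=C(O[Si](C)(C)C)c2cc1O[Si](C)(C)C | intermediate
6 | hydroxy(tosyloxy)iodobenzene (Koser's reagent) | Cc1ccc(cc1)S(=O)(=O)OI(O)c1ccccc1 | starting material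
7 | 1,2,4-trimethoxybenzene | COc1ccc(OC)c(OC)c1 | starting material
8 | enolonium tosylate: {[7-methoxy-6-(trimethylsilyloxy)-2H-chromen-4-yl]oxy}(phenyl)(tosyloxy)iodane, O-bound trivalent-iodine enolate with electrophilic C3 | COc1cc2OCC=C(OI(c3ccccc3)OS(=O)(=O)c3ccc(C)cc3)c2cc1O[Si](C)(C)C | intermediate
9 | (±)-7-methoxy-3-(2,4,5-trimethoxyphenyl)-6-(trimethylsilyloxy)chroman-4-one (racemic) | COc1cc2OCC(c3cc(OC)c(OC)cc3OC)C(=O)c2cc1O[Si](C)(C)C | intermediate
10 | (±)-6-hydroxy-7-methoxy-3-(2,4,5-trimethoxyphenyl)chroman-4-one (racemic) | COc1cc2OCC(c3cc(OC)c(OC)cc3OC)C(=O)c2cc1O | intermediate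
11 | 6-hydroxy-7-methoxy-3-(2,4,5-trimethoxyphenyl)-4H-chromen-4-one | COc1cc2occ(-c3cc(OC)c(OC)cc3OC)c(=O)c2cc1O | target

**Total step count:** 4
**Longest linear sequence:** 4 steps (1 → 4 → 5 → 10 → 11; 2, 6 and 7 are bought)

**Steps most likely to fail, with fallbacks**

Step 3 (key coupling). The enolonium species may collapse to the chromone by hydride shift from C2, or it may oxidise the arene or the silyl-capped ring A instead of being attacked at C3. The fallback moves the polarity reversal to the other partner and sets out from 5 and 7. Arene 7 is treated with MesI(OAc)2 and TfOH in CH2Cl2 at 0 °C, attacking iodine through the same C5, to give mesityl(2,4,5-trimethoxyphenyl)iodonium triflate F1. F1 then arylates silyl enol ether 5 with Cu(OTf)2 (10 mol%) in CH2Cl2 at rt, through an aryl–copper intermediate in the trivalent state that transfers the less hindered aryl group. Acidic work-up removes the aryl silyl group and the route is rejoined at 10.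

Step 4 (dehydrogenation). Iodine may iodinate the electron-rich rings or the phenol may be oxidised at 110 °C. The fallback sets out from 10 and avoids halogen and heat. Compound 10 is resilylated (TMSOTf, Et3N, CH2Cl2, 0 °C; pentane filtration) to 7-methoxy-3-(2,4,5-trimethoxyphenyl)-4,6-bis(trimethylsilyloxy)-2H-chromene F2, with the phenol capped again. F2 is then oxidised with DDQ (1.1 equiv) and 2,4,6-collidine in CH2Cl2 at 0 °C by hydride abstraction from C2, giving the 4-silyloxybenzopyrylium ion. Aqueous acid work-up removes both silyl groups and gives 11.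

Step 1 (ring C construction). Acylation in triflic acid may give isomer mixtures or demethylation, and the hydroquinone-type phenolate may be air-oxidised in NaOH. The fallback builds ring C differently, setting out from 1. Acetylation with AcOH and BF3·OEt2 at 90 °C gives 1-(2,5-dihydroxy-4-methoxyphenyl)ethanone F3. Condensation with DMF-DMA (1.5 equiv, toluene, 80 °C, kept mild to avoid O-methylation) gives (E)-1-(2,5-dihydroxy-4-methoxyphenyl)-3-(dimethylamino)prop-2-en-1-one F4. Aqueous HCl in EtOH closes F4 to 6-hydroxy-7-methoxy-4H-chromen-4-one F5. Transfer hydrogenation of the C2=C3 bond (Pd/C, HCO2NH4, MeOH, 60 °C, stopped after one equivalent of hydrogen) rejoins the route at 4.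

**Further compounds**
F1 | step 3 | mesityl(2,4,5-trimethoxyphenyl)iodonium triflate | COc1cc(OC)c(cc1OC)[I+]c1c(C)cc(C)cc1C.[O-]S(=O)(=O)C(F)(F)F
F2 | step 4 | 7-methoxy-3-(2,4,5-trimethoxyphenyl)-4,6-bis(trimethylsilyloxy)-2H-chromene | COc1cc2OCC(c3cc(OC)c(OC)cc3OC)=C(O[Si](C)(C)C)c2cc1O[Si](C)(C)C
F3 | step 1 | 1-(2,5-dihydroxy-4-methoxyphenyl)ethanone | COc1cc(O)c(C(C)=O)cc1O
F4 | step 1 | (E)-1-(2,5-dihydroxy-4-methoxyphenyl)-3-(dimethylamino)prop-2-en-1-one | COc1cc(O)c(C(=O)/C=C/N(C)C)cc1O
F5 | step 1 | 6-hydroxy-7-methoxy-4H-chromen-4-one | COc1cc2occc(=O)c2cc1O
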